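Readings and results were computed from invented constants.

Per minute, some fraction of the Q in a flask may pass into L, which nobody reads. I suppose that L comes from Q, and I want that fraction.

| flask | D | X | temperature | remark | time |
|---|---|---|---|---|---|
| east | 0.50 M | 0.77 M | 45 °C | run made earlier |  |
| west | 0.50 M | 1.2 M | 56 °C | run made earlier |  |
| south | 1 M | 0.55 M | 45 °C | run made earlier |  |
| dusk | 0.50 M | 0.550 M | 40 °C |  | 30 min |
| dawn | 0.50 M | 0.550 M | 60 °C |  | 30 min |

- east (time / min: Q / %, Z / %): 2.50: 12, 4; 8.00: 24, 17; 12.0: 31, 19; 20.0: 41, 21; 30.0: 43, 26; 40.0: 49, 24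
- west (time / min: Q / %, Z / %): 2.50: 27, 18; 5.00: 43, 26; 10.0: 50, 31; 12.0: 50, 32; 15.0: 54, 29; 20.0: 50, 31
- south (time / min: Q / %, Z / %): 3.00: 8, 7; 5.00: 13, 3; 10.0: 21, 12; 20.0: 25, 12; 40.0: 31, 15

(each reading ± 2 percentage points)

- the earlier runs were read with a standard deviation of 2 percentage points

* the flask that comes out highest in share of Q in all that became Q or Z or L, or "all alike" when all lie within 1.5 percentage points (dusk / dawn / all alike)
* share of Q in all that became Q or Z or L, dusk
* share of Q in all that became Q or Z or L, dawn

Let the share asked for be y = Q/(Q + Z + L), and let s = Q/(Q + Z) be the split between the two read products (the selectivity). If Q stays roughly steady for a time t, then L ≈ κ·Q·t, and dividing through by Q gives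

1/y = 1/s + κ·t

The dawn flask looks nearly like the west run, and the dusk flask like the east run. The last reading of east gives s = 67.1%, and that of south, with twice the D, gives 67.4%, about the same. The hotter west run gives a lower split, 61.7%.

West leaves 19.0% of its D unread at its last reading. Counting all of that as L gives the leak constant, the first-order loss of Q per minute, κ = 0.0190 /min. This is a rough estimate for 56 °C, and it may run high, since the unread part may also hold leftover D.

My reckoning for dawn, using the west split and κ as they stand:

y = 45.7%

For dusk, the same κ gives a low estimate of 48.5%, and no leak gives a high estimate of 67.1%. The low estimate is above my dawn figure, and dusk is colder than west, so I put dusk just under the high estimate.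

The forecast also names dusk, but at 57%, below my dusk figure, and 49% for dawn, above mine, saying “this rests on the assumed L”.

The simulation gives 65.9% for dusk and 47.5% for dawn, so dusk comes out highest.

    D + X ⇌ Q (K = 11.0 /M, k = 0.190 /M/min, Ea = 67.0 kJ/mol, ΔH = −10.0 kJ/mol)
    D + X ⇌ Z (K = 4.40 /M, k = 0.120 /M/min, Ea = 78.0 kJ/mol, ΔH = −12.0 kJ/mol)
    Q → L (k = 0.0150 /min, Ea = 111 kJ/mol)
    (constants at 60 °C)

At 30 min, the amounts in the dawn flask give κ = 0.0137 /min, below the figure from west. The dawn share answers in part to the time allowed, acting together with the back reaction of Z to D + X: left until 300 min, dawn stands at 7.00% instead of 47.5%, and at 30 min without that back reaction it stands at 37.2%. Carrying this κ and the dawn split to the same flask left until 50 min, the rule gives 42.1%, and that flask gives 39.6%.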